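If each portion of free catalyst lost takes with it a fixed fraction of the starting material then left, the fraction converted depends on the amount of catalyst lost and not on the starting material charged. The problem stands below.

| flask | starting material | gas phase | free catalyst | remark | time |
|---|---|---|---|---|---|
| dawn | 2 M | 200 mM (held) | 300 mM | run made earlier |  |
| noon | 3 M | 200 mM (held) | 600 mM | run made earlier |  |
| flask | 3.0 M | 200 mM (held) | 300 mM |  | 40 min |

- dawn (time / min: product / %): 2.00: 3.6; 6.00: 11.5; 12.0: 23.1; 15.0: 27.0; 25.0: 37.2; 30.0: 39.1; 40.0: 41.8
- noon (time / min: product / %): 4.00: 8.9; 10.0: 21.9; 20.0: 41.5; 30.0: 54.5; 40.0: 61.9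

(standard deviation of a reading: 0.3 percentage points)

1. the product standing at 40 min, as a percentage of the starting material charged
2. the change that raises the amount of product at 40 min, in percent of the starting material charged most ("none" if none brings more than 2 percentage points) (eta / beta / gamma / none)
3. amount of product at 40 min, in percent of the starting material charged, after beta

- eta: doubling the amount of free catalyst, all else as stated
- beta: doubling the saturation concentration of gas phase, all else as stated
- gamma: doubling the transfer coefficient of the gas phase, all else as stated

- the numbers in the tables scatter by 0.3 percentage points (one standard deviation)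
- at the start none of the gas phase is in solution

The dawn run has nearly stopped, gaining 2.7 percentage points in its last 10.0 min with 58.2 % of its starting material left. It reads 1.80 L mol⁻¹ for the conversion capacity, defined as the natural logarithm of charge over remainder, divided by the catalyst lost, here taken as the dawn charge of catalyst, a kind of selectivity factor. The noon run, reckoned on its own catalyst charge, at 1.61 L mol⁻¹ and still climbing, stands lower. The flask carries the same charge of catalyst as the dawn run, so this reckoning gives 41.8 % for it. In this reckoning doubling the catalyst puts the ceiling at 66.1 %, while beta leaves the capacity unchanged. The forecast gives 37 %, chooses eta as well and differs on beta, which it puts at 57 %, on the ground that “Beta doubles the rate at most”.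

The flask gives 41.0 %, and eta is best at 21 points, while beta reaches 43.0 %.

    gas phase ⇌ dissolved gas, rate k1*(csat - [dissolved gas]) (kL = 0.550 min⁻¹)
    dissolved gas ⇌ dormant form (K = 10.0, k = 0.0850 min⁻¹)
    starting material + dissolved gas + free catalyst → free catalyst + product (k = 1.20 L² mol⁻² min⁻¹)
    dissolved gas + free catalyst → spent catalyst (k = 0.640 L mol⁻¹ min⁻¹)

In this flask the gas transfer could deliver 147 % of the charge by 40 min into a solution kept empty, far more than the 41.0 % of product standing, yet free catalyst is down to 6.12 % with 59 % of starting material left. The capacity applied to the 93.9 % of this flask's catalyst spent gives 39.8 %.

In the neighbour flask with 1.2 M of free catalyst, 68.5 % is spent at 40.0 min, so the capacity gives 77.2 %; the computed flask stands at 78.6 %.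

The runs are simulated with made-up constants; the scatter is artificial.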